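**Plan**

- Retrosynthesis: C2 epimerisation, ester reduction and C2=C3 hydrogenation lead back to dihydrofuran 10. Its O1–C5 bond is cut to aroyl cyclopropane 9, which is cut at C3–C4 (and the temporary C3–C5 bond) into keto ester 7 and cyclic sulfate 6. The aryl–CH2 bond of the benzyl group goes back to Grignard reagent 1 and glycidyl ether 2.
- Enabling feature: in the oxolane, O1 and C2 with its aryl group are the oxygen and carbonyl carbon of an aroyl ketone sitting on C3, and C3–C4–C5 can be a cyclopropane, so ring expansion only has to make O1–C5.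
- Forward order: aryl–CH2 bond (step 1), cyclopropane bonds C3–C4 and C3–C5 (step 4), oxolane ring by O1–C5 closure with loss of C3–C5 (step 5), then saturation and adjustment of C3 and C2 (steps 6 to 8).
- Stereochemistry: C4 comes from (R)-benzyl glycidyl ether through one SN2 inversion in step 4; C3 from hydrogenation anti to the C4 benzyl group; C2 from acid equilibration to the 2,3-trans isomer.

Key step: step 5

Remark: the SMILES is read as the (2S,3R,4R)-oxolane (aryl trans to CH2OH, CH2OH cis to benzyl); 1 (as its THF solution), 2 and 7 are taken as purchased.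

**Route**

Step 1
Reactants: 1 3,4,5-trimethoxyphenylmagnesium bromide; 2 (2R)-2-[(benzyloxy)methyl]oxirane ((R)-benzyl glycidyl ether)
Product: 3 (2R)-1-(benzyloxy)-3-(3,4,5-trimethoxyphenyl)propan-2-ol
Conditions: CuI (10 mol%), THF, −30 to 0 °C; aq. NH4Cl
Reagents that add atoms: none
Why: Copper-catalysed Grignard opening of a terminal epoxide is an SN2 attack at the unsubstituted carbon, so the stereocentre of 2 is carried unchanged into 3 as the (R)-carbinol.

Step 2
Reactants: 3 (2R)-1-(benzyloxy)-3-(3,4,5-trimethoxyphenyl)propan-2-ol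
Product: 4 (2R)-3-(3,4,5-trimethoxyphenyl)propane-1,2-diol
Conditions: H2 (1 atm), Pd/C (10 wt%), EtOH, rt
Reagents that add atoms: none
Why: Hydrogenolysis of the benzyl ether frees the primary alcohol, while the aryl–CH2 bond carries no heteroatom and the stereocentre is not involved.

Step 3
Reactants: 4 (2R)-3-(3,4,5-trimethoxyphenyl)propane-1,2-diol
Product: 6 (4R)-4-[(3,4,5-trimethoxyphenyl)methyl]-1,3,2-dioxathiolane 2,2-dioxide, via cyclic sulfite 5 (not isolated)
Conditions: SOCl2, Et3N, CH2Cl2, 0 °C; then RuCl3 (0.5 mol%), NaIO4, MeCN/H2O, 0 °C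
Reagents that add atoms: thionyl chloride, O=S(Cl)Cl; sodium periodate, [Na+].[O-]I(=O)(=O)=O
Why: Cyclic sulfite formation and RuO4-catalysed oxidation to the cyclic sulfate is the standard activation of a 1,2-diol as a 1,2-dielectrophile; no bond to the stereocentre is broken, and the brief catalytic oxidation at 0 °C is of the kind methoxybenzyl groups tolerate.

Step 4
Reactants: 6 (4R)-4-[(3,4,5-trimethoxyphenyl)methyl]-1,3,2-dioxathiolane 2,2-dioxide; 7 methyl 3-oxo-3-(3,4,5-trimethoxyphenyl)propanoate
Product: 9 methyl (2S)-1-(3,4,5-trimethoxybenzoyl)-2-[(3,4,5-trimethoxyphenyl)methyl]cyclopropane-1-carboxylate (C1 epimer mixture), via ring-opened sodium alkyl sulfate 8 (not isolated)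
Conditions: NaH (2.2 equiv), DME, 0 °C to reflux
Reagents that add atoms: none
Why: In this double C-alkylation of an active methylene compound by a cyclic sulfate, the sodium enolate of 7 opens 6 at the primary carbon and the regenerated enolate displaces the secondary sulfate in a 3-exo-tet SN2 closure with inversion, turning the (R)-carbinol carbon into the (S)-configured benzyl-bearing cyclopropane carbon, while C1 forms as an inconsequential epimer mixture.

Step 5
Reactants: 9 methyl (2S)-1-(3,4,5-trimethoxybenzoyl)-2-[(3,4,5-trimethoxyphenyl)methyl]cyclopropane-1-carboxylate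
Product: 10 methyl (4R)-2-(3,4,5-trimethoxyphenyl)-4-[(3,4,5-trimethoxyphenyl)methyl]-4,5-dihydrofuran-3-carboxylate
Conditions: DABCO (30 mol%), DMSO, 120 °C
Reagents that add atoms: none
Why: DABCO attacks the unsubstituted methylene carbon (C3) of the doubly activated cyclopropane in an SN2 homoconjugate opening that breaks C1–C3 and gives an ammonium-bearing keto ester enolate, whose ketone oxygen then displaces DABCO from the same primary carbon, forming O1–C5 of the dihydrofuran. The closest known reaction type is the amine- or iodide-catalysed Cloke–Wilson rearrangement of 1-acylcyclopropane-1-carboxylates to 4,5-dihydrofuran-3-carboxylates; the iodide-catalysed isomerisation of N-acylaziridines to oxazolines shows the same preference of a nucleophile in neutral medium for the methylene terminus. The one ring closes in a 5-exo-tet mode. No stereocentre is created: C4 of 10 is the benzyl-bearing cyclopropane carbon, at which no bond is made or broken, and C1 becomes sp2, so both C1 epimers of 9 converge on 10. The selectivity needed is opening at CH2 and not at the benzyl-bearing CH (which would lead to the 5-benzyl isomer); it should be secured by the steric sensitivity of amine quaternisation and of enolate O-alkylation (primary over secondary carbon), by the reversibility of ring opening, which lets the faster-closing primary ammonium enolate drain the mixture, and by the absence of Lewis or Brønsted acid that would favour cleavage toward the more substituted carbon.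

Step 6
Reactants: 10 methyl (4R)-2-(3,4,5-trimethoxyphenyl)-4-[(3,4,5-trimethoxyphenyl)methyl]-4,5-dihydrofuran-3-carboxylate
Product: 11 methyl (2R,3S,4R)-2-(3,4,5-trimethoxyphenyl)-4-[(3,4,5-trimethoxyphenyl)methyl]oxolane-3-carboxylate (all-cis)
Conditions: H2 (5 bar), Pd/C (10 wt%), EtOAc, rt
Reagents that add atoms: none
Why: Heterogeneous syn hydrogenation of the tetrasubstituted enol ether double bond should take place on the face opposite the adjacent C4 benzyl group, which sets C3 as required (ester cis to benzyl) and C2 provisionally cis, giving the all-cis ester.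

Step 7
Reactants: 11 methyl (2R,3S,4R)-2-(3,4,5-trimethoxyphenyl)-4-[(3,4,5-trimethoxyphenyl)methyl]oxolane-3-carboxylate
Product: 12 [(2R,3R,4R)-2-(3,4,5-trimethoxyphenyl)-4-[(3,4,5-trimethoxyphenyl)methyl]oxolan-3-yl]methanol (all-cis)
Conditions: LiAlH4, THF, −10 to 0 °C; aq. sodium potassium tartrate
Reagents that add atoms: none
Why: Hydride reduction of the ester to the primary alcohol is faster at low temperature than enolisation, so the kinetically set, epimerisable C3 centre is fixed as a non-enolisable hydroxymethyl-bearing carbon.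

Step 8
Reactants: 12 [(2R,3R,4R)-2-(3,4,5-trimethoxyphenyl)-4-[(3,4,5-trimethoxyphenyl)methyl]oxolan-3-yl]methanol
Product: 13 [(2S,3R,4R)-2-(3,4,5-trimethoxyphenyl)-4-[(3,4,5-trimethoxyphenyl)methyl]oxolan-3-yl]methanol (target)
Conditions: BF3·OEt2 (0.2 equiv), CH2Cl2, −20 to 0 °C; aq. NaHCO3
Reagents that add atoms: none
Why: Acid-catalysed epimerisation of a 2-aryl oxolane through reversible SN1 opening of the benzylic C2–O1 bond and 5-exo reclosure by the C5 hydroxyl, the reaction type that interconverts cis and trans 2-aryl tetrahydrofuran lignans, should drain the strained all-cis isomer into the thermodynamically preferred 2,3-trans isomer, with C3 and C4 untouched.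

**Compound list**

1 | 3,4,5-trimethoxyphenylmagnesium bromide | COc1cc([Mg]Br)cc(OC)c1OC | starting material
2 | (2R)-2-[(benzyloxy)methyl]oxirane ((R)-benzyl glycidyl ether) | c1ccccc1COC[C@H]1CO1 | starting material
3 | (2R)-1-(benzyloxy)-3-(3,4,5-trimethoxyphenyl)propan-2-ol | c1ccccc1COC[C@H](O)Cc1cc(OC)c(OC)c(OC)c1 | intermediate
4 | (2R)-3-(3,4,5-trimethoxyphenyl)propane-1,2-diol | OC[C@H](O)Cc1cc(OC)c(OC)c(OC)c1 | intermediate
5 | (4R)-4-[(3,4,5-trimethoxyphenyl)methyl]-1,3,2-dioxathiolane 2-oxide (both sulfur epimers) | O=S1OC[C@@H](Cc2cc(OC)c(OC)c(OC)c2)O1 | intermediate (not isolated)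
6 | (4R)-4-[(3,4,5-trimethoxyphenyl)methyl]-1,3,2-dioxathiolane 2,2-dioxide | O=S1(=O)OC[C@@H](Cc2cc(OC)c(OC)c(OC)c2)O1 | intermediate
7 | methyl 3-oxo-3-(3,4,5-trimethoxyphenyl)propanoate | COC(=O)CC(=O)c1cc(OC)c(OC)c(OC)c1 | starting material
8 | sodium (2S)-5-methoxy-5-oxo-4-(3,4,5-trimethoxybenzoyl)-1-(3,4,5-trimethoxyphenyl)pentan-2-yl sulfate (C4 epimers, present as its sodium enolate) | COC(=O)C(C[C@@H](Cc1cc(OC)c(OC)c(OC)c1)OS(=O)(=O)[O-])C(=O)c1cc(OC)c(OC)c(OC)c1.[Na+] | intermediate (not isolated)
9 | methyl (2S)-1-(3,4,5-trimethoxybenzoyl)-2-[(3,4,5-trimethoxyphenyl)methyl]cyclopropane-1-carboxylate (C1 epimer mixture) | COC(=O)C1(C(=O)c2cc(OC)c(OC)c(OC)c2)C[C@@H]1Cc1cc(OC)c(OC)c(OC)c1 | intermediate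
10 | methyl (4R)-2-(3,4,5-trimethoxyphenyl)-4-[(3,4,5-trimethoxyphenyl)methyl]-4,5-dihydrofuran-3-carboxylate | COC(=O)C1=C(c2cc(OC)c(OC)c(OC)c2)OC[C@@H]1Cc1cc(OC)c(OC)c(OC)c1 | intermediate
11 | methyl (2R,3S,4R)-2-(3,4,5-trimethoxyphenyl)-4-[(3,4,5-trimethoxyphenyl)methyl]oxolane-3-carboxylate (all-cis) | COc1cc(C[C@H]2CO[C@@H](c3cc(OC)c(OC)c(OC)c3)[C@H]2C(=O)OC)cc(OC)c1OC | intermediate
12 | [(2R,3R,4R)-2-(3,4,5-trimethoxyphenyl)-4-[(3,4,5-trimethoxyphenyl)methyl]oxolan-3-yl]methanol (all-cis) | COc1cc(C[C@H]2CO[C@@H](c3cc(OC)c(OC)c(OC)c3)[C@H]2CO)cc(OC)c1OC | intermediate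
13 | [(2S,3R,4R)-2-(3,4,5-trimethoxyphenyl)-4-[(3,4,5-trimethoxyphenyl)methyl]oxolan-3-yl]methanol (CNP0321241.1) | COc1cc(C[C@H]2CO[C@H](c3cc(OC)c(OC)c(OC)c3)[C@H]2CO)cc(OC)c1OC | target

Total step count: 8. Longest linear sequence: 8 steps (2 to 13).

**Steps most likely to fail**

1. Step 5. The catalyst may open the cyclopropane at the benzyl-bearing carbon instead of the methylene carbon, so that oxygen closes onto the wrong carbon, or it may fail to turn over before the methyl ester is attacked. The fallback sets out from Grignard reagent 1 and returns at 10, with the regiochemistry fixed before any C–O bond is made.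
   - Dimethyl malonate and (R)-epichlorohydrin (NaOMe, MeOH, reflux) should give methyl (1S,5R)-2-oxo-3-oxabicyclo[3.1.0]hexane-1-carboxylate F1, in which the oxygen-bearing carbon is already tied into a lactone.
   - 1 with CuI (THF, −30 °C) should open the cyclopropane of F1 at its only methylene carbon to give methyl (3S,4R)-2-oxo-4-[(3,4,5-trimethoxyphenyl)methyl]oxolane-3-carboxylate F2.
   - Krapcho demethoxycarbonylation (LiCl, wet DMSO, 140 °C) should give (4R)-4-[(3,4,5-trimethoxyphenyl)methyl]oxolan-2-one F3.
   - C-acylation (LiHMDS, 2 equiv, THF, −78 °C; 3,4,5-trimethoxybenzoyl chloride) should give (3S,4R)-3-(3,4,5-trimethoxybenzoyl)-4-[(3,4,5-trimethoxyphenyl)methyl]oxolan-2-one F4.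
   - HCl in dry MeOH at reflux (lactone methanolysis, hemiketalisation onto the aryl ketone, dehydration) should convert F4 into 10.

2. Step 8. During the acid equilibration the ring-opened C2 benzylic cation may be captured by the electron-rich 3,4,5-trimethoxybenzyl ring (Friedel–Crafts closure to an aryltetralin) faster than the trans oxolane accumulates, or equilibration may stall. The fallback sets out from 10 and returns at the target 13; it replaces steps 6 to 8 by one kinetically controlled ring closure.
   - Aqueous acid (2 M HCl, THF, 50 °C) should hydrolyse the enol ether of 10, and the freed γ-hydroxy β-keto ester should lactonise to the keto lactone F4 described above. Its enolisable C3 settles trans to the benzyl group, which is the arrangement that becomes 3,4-cis in the oxolane.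
   - LiAlH4 (THF, 0 °C) should reduce ketone and lactone to (2R,3R)-2-[hydroxy(3,4,5-trimethoxyphenyl)methyl]-3-[(3,4,5-trimethoxyphenyl)methyl]butane-1,4-diol F5 as a mixture of carbinol epimers.
   - A single low-temperature ionisation of the benzylic alcohol (BF3·OEt2, CH2Cl2, −78 °C, short contact) should let the 1,4-hydroxyl close the oxolane trans to the C3 substituent, giving 13 without holding the product under ionising conditions.

3. Step 4. In the ring-closing displacement the enolate oxygen may attack the secondary sulfate (5-exo O-alkylation), or the sulfate may be eliminated, instead of the 3-exo C-alkylation. The fallback sets out from cyclic sulfate 6 and returns at 9.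
   - Dimethyl malonate (NaH, DME, reflux), which alkylates only on carbon, should give dimethyl (2S)-2-[(3,4,5-trimethoxyphenyl)methyl]cyclopropane-1,1-dicarboxylate F6.
   - One equivalent of KOH (MeOH/H2O, 0 °C to rt, then HCl) should hydrolyse the less hindered ester trans to the benzyl group to (1R,2S)-1-(methoxycarbonyl)-2-[(3,4,5-trimethoxyphenyl)methyl]cyclopropane-1-carboxylic acid F7.
   - (COCl)2 with catalytic DMF (CH2Cl2, 0 °C) should give methyl (1S,2S)-1-(chlorocarbonyl)-2-[(3,4,5-trimethoxyphenyl)methyl]cyclopropane-1-carboxylate F8.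
   - Fe(acac)3-catalysed acylation of Grignard reagent 1 (THF, −78 °C) should give 9 as a single C1 epimer, which enters step 5 unchanged.

**Further compounds**

F1 | step 5 | methyl (1S,5R)-2-oxo-3-oxabicyclo[3.1.0]hexane-1-carboxylate | O=C1OC[C@@H]2C[C@]12C(=O)OC
F2 | step 5 | methyl (3S,4R)-2-oxo-4-[(3,4,5-trimethoxyphenyl)methyl]oxolane-3-carboxylate | O=C1OC[C@H](Cc2cc(OC)c(OC)c(OC)c2)[C@H]1C(=O)OC
F3 | step 5 | (4R)-4-[(3,4,5-trimethoxyphenyl)methyl]oxolan-2-one | O=C1OC[C@H](Cc2cc(OC)c(OC)c(OC)c2)C1
F4 | step 5 | (3S,4R)-3-(3,4,5-trimethoxybenzoyl)-4-[(3,4,5-trimethoxyphenyl)methyl]oxolan-2-one | O=C1OC[C@H](Cc2cc(OC)c(OC)c(OC)c2)[C@H]1C(=O)c1cc(OC)c(OC)c(OC)c1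
F5 | step 8 | (2R,3R)-2-[hydroxy(3,4,5-trimethoxyphenyl)methyl]-3-[(3,4,5-trimethoxyphenyl)methyl]butane-1,4-diol (carbinol epimers) | OC[C@H](Cc1cc(OC)c(OC)c(OC)c1)[C@H](CO)C(O)c1cc(OC)c(OC)c(OC)c1
F6 | step 4 | dimethyl (2S)-2-[(3,4,5-trimethoxyphenyl)methyl]cyclopropane-1,1-dicarboxylate | COC(=O)C1(C(=O)OC)C[C@@H]1Cc1cc(OC)c(OC)c(OC)c1
F7 | step 4 | (1R,2S)-1-(methoxycarbonyl)-2-[(3,4,5-trimethoxyphenyl)methyl]cyclopropane-1-carboxylic acid | COC(=O)[C@]1(C(=O)O)C[C@@H]1Cc1cc(OC)c(OC)c(OC)c1
F8 | step 4 | methyl (1S,2S)-1-(chlorocarbonyl)-2-[(3,4,5-trimethoxyphenyl)methyl]cyclopropane-1-carboxylate | COC(=O)[C@]1(C(=O)Cl)C[C@@H]1Cc1cc(OC)c(OC)c(OC)c1
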